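The pyranone ring is cut at C3–C4. C3 is benzylic to ring B, and the 2'-oxygen of that ring stands ortho to C1'. Once this oxygen is freed beside a benzylic leaving group, C3 becomes the electrophilic end of an ortho-quinone methide. A chiral triazolylidene meanwhile reverses the polarity of the ring A formyl carbon C4. A single operation therefore forms C3–C4, closes the six-membered ring and sets C3 from a racemate. The precursor already holds the O1–C2 ether: a 2-alkoxy-4,6-bis(MOM-oxy)-5-methylbenzaldehyde tied to a benzylic p-tolyl sulfone whose aryl group carries 2'-OTIPS, 4'-OMOM and 5'-geranyl. A C3 carbanion is no option, because it would expel the ring A aryloxide.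

Key step: step 11

Remarks on the design (isoflavanone numbering: O1, C2, C3, C4, C4a–C8a; primed atoms in ring B; geranyl = (2E)-3,7-dimethylocta-2,6-dien-1-yl; MOM = CH2OCH3; TIPS = Si(i-Pr)3)
- Ring A of the target holds three oxygens (O1, 5-O, 7-O), and 2-methylresorcinol brings only the two that flank the methyl group. O1 is therefore added para to the methyl group by C–H borylation/oxidation, which also avoids partial protection of a methylphloroglucinol aldehyde with two chelated hydroxyls that are hard to tell apart.
- O-2' carries TIPS and not a smaller silyl group. A small silyl ether ortho to a formyl group or to a benzylic alkoxide could be lost or migrate in steps 7–9, and a free O-2' would open the epoxide to a dihydrobenzofuranol. Fluoride still cleaves the aryl TIPS ether readily.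
- p-Toluenesulfinate stays as the leaving group. It is far less basic than a carboxylate, so it should spare the labile C3–H of the product, and it can re-add reversibly to the methide and so store it.
- The sense of induction for this new acceptor cannot be derived from analogy. Of the two equally available enantiomers of the triazolium salt, the one that gives (3R) is meant; the first run shows which it is.

Step 1
Reactants: 1 2-methylresorcinol
Product: 2 1,3-bis(methoxymethoxy)-2-methylbenzene
Conditions: NaH (2.4 equiv), MOMCl (2.4 equiv), DMF, 0 °C to rt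
Reagents that add atoms: chloromethyl methyl ether (MOMCl), COCCl
Why: Williamson O-alkylation of the bis-phenoxide with a very reactive α-chloro ether, in which the two hydroxyls are equivalent so that no selectivity is needed.

Step 2
Reactants: 2 1,3-bis(methoxymethoxy)-2-methylbenzene
Product: 4 3,5-bis(methoxymethoxy)-4-methylphenol, via aryl pinacol boronate 3 (not isolated)
Conditions: [Ir(OMe)(cod)]2 (1 mol %), dtbpy (2 mol %), B2pin2 (1.0 equiv), THF, 80 °C; then 30% aq H2O2, aq NaOH, THF, 0 °C to rt
Reagents that add atoms: bis(pinacolato)diboron, CC1(C)OB(OC1(C)C)B1OC(C)(C)C(C)(C)O1 (boron of 3); hydrogen peroxide, OO (phenol oxygen of 4)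
Why: Sterically governed iridium-catalysed aromatic C–H borylation should touch only the one C–H without an ortho substituent (para to the methyl group), and basic peroxide oxidation of the boronate then delivers the future O1, the MOM ethers being inert to both stages.

Step 3
Reactants: 4 3,5-bis(methoxymethoxy)-4-methylphenol
Product: 5 2-hydroxy-4,6-bis(methoxymethoxy)-5-methylbenzaldehyde
Conditions: MgCl2 (2.5 equiv), Et3N (4 equiv), (CH2O)n (6 equiv), MeCN, 75 °C; cold aq citric acid work-up
Reagents that add atoms: formaldehyde (as paraformaldehyde), C=O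
Why: Casnati–Skattebøl ortho-formylation, in which the magnesium phenoxide delivers formaldehyde only ortho to the free hydroxyl (two equivalent sites, para site blocked by methyl) and a second formaldehyde oxidises the benzylic alkoxide to the aldehyde.

Step 4
Reactants: 6 5-bromo-2,4-dihydroxybenzaldehyde
Product: 7 5-bromo-2-hydroxy-4-(methoxymethoxy)benzaldehyde
Conditions: MOMCl (1.05 equiv), K2CO3 (1.1 equiv), acetone, 0 °C to rt
Reagents that add atoms: chloromethyl methyl ether (MOMCl), COCCl
Why: Selective Williamson alkylation of the more acidic, unchelated 4-OH, the 2-OH being held back by its hydrogen bond to the formyl group.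

Step 5
Reactants: 7 5-bromo-2-hydroxy-4-(methoxymethoxy)benzaldehyde
Product: 8 5-bromo-4-(methoxymethoxy)-2-(triisopropylsilyloxy)benzaldehyde
Conditions: TIPSCl (1.3 equiv), imidazole (2.5 equiv), DMF, rt to 40 °C
Reagents that add atoms: chlorotriisopropylsilane (TIPSCl), CC(C)[Si](Cl)(C(C)C)C(C)C
Why: Imidazole-promoted O-silylation of the only remaining hydroxyl, which installs the fluoride-labile trigger in a form robust enough for the basic steps that follow.

Step 6
Reactants: 8 5-bromo-4-(methoxymethoxy)-2-(triisopropylsilyloxy)benzaldehyde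
Product: 9 4-(methoxymethoxy)-5-(4,4,5,5-tetramethyl-1,3,2-dioxaborolan-2-yl)-2-(triisopropylsilyloxy)benzaldehyde
Conditions: B2pin2 (1.2 equiv), Pd(dppf)Cl2 (4 mol %), KOAc (3 equiv), 1,4-dioxane, 85 °C
Reagents that add atoms: bis(pinacolato)diboron, CC1(C)OB(OC1(C)C)B1OC(C)(C)C(C)(C)O1
Why: Miyaura borylation turns the aryl bromide into a nucleophile under weakly basic conditions that tolerate the free formyl group, which a bromine–lithium exchange would not.

Step 7
Reactants: 9 4-(methoxymethoxy)-5-(4,4,5,5-tetramethyl-1,3,2-dioxaborolan-2-yl)-2-(triisopropylsilyloxy)benzaldehyde; 10 geranyl bromide, (2E)-1-bromo-3,7-dimethylocta-2,6-diene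
Product: 11 5-geranyl-4-(methoxymethoxy)-2-(triisopropylsilyloxy)benzaldehyde
Conditions: Pd(PPh3)4 (5 mol %), K2CO3 (2 equiv), THF/H2O (9:1), 45 °C
Reagents that add atoms: none
Why: Suzuki–Miyaura allyl–aryl coupling, in which zerovalent palladium ionises the allylic bromide and, after transmetalation, the aryl group is delivered to the unsubstituted allyl terminus, so the linear (E)-geranyl arene should result.

Step 8
Reactants: 11 5-geranyl-4-(methoxymethoxy)-2-(triisopropylsilyloxy)benzaldehyde
Product: 12 rac-2-[5-geranyl-4-(methoxymethoxy)-2-(triisopropylsilyloxy)phenyl]oxirane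
Conditions: Me3SI (1.5 equiv), NaH (1.4 equiv), DMSO/THF, 0 °C to rt; filtration through Et3N-deactivated silica
Reagents that add atoms: trimethylsulfonium iodide, C[S+](C)C.[I-]
Why: Corey–Chaykovsky epoxidation acts on the carbonyl only and leaves the geranyl alkenes alone, the betaine closes faster than the bulky silyl group can migrate, and the new centre is racemic, which does not matter because C3 is flattened in step 11.

Step 9
Reactants: 5 2-hydroxy-4,6-bis(methoxymethoxy)-5-methylbenzaldehyde; 12 rac-2-[5-geranyl-4-(methoxymethoxy)-2-(triisopropylsilyloxy)phenyl]oxirane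
Product: 13 rac-2-{2-[5-geranyl-4-(methoxymethoxy)-2-(triisopropylsilyloxy)phenyl]-2-hydroxyethoxy}-4,6-bis(methoxymethoxy)-5-methylbenzaldehyde
Conditions: 12 (1.2 equiv), Cs2CO3 (0.2 equiv), anhydrous DMF, 70 °C
Reagents that add atoms: none
Why: Base-catalysed SN2 opening of a terminal epoxide by a phenoxide in an aprotic solvent should go to the open CH2 because the ortho-OTIPS group screens the benzylic carbon, and with only catalytic base the benzylic alkoxide is protonated by the next phenol before the silyl group can move.

Step 10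
Reactants: 13 rac-2-{2-[5-geranyl-4-(methoxymethoxy)-2-(triisopropylsilyloxy)phenyl]-2-hydroxyethoxy}-4,6-bis(methoxymethoxy)-5-methylbenzaldehyde
Product: 14 rac-2-{2-[5-geranyl-4-(methoxymethoxy)-2-(triisopropylsilyloxy)phenyl]-2-tosylethoxy}-4,6-bis(methoxymethoxy)-5-methylbenzaldehyde
Conditions: p-TolSO2H (1.3 equiv, freshly liberated from its sodium salt), 4 Å MS, CH2Cl2, 0 °C to rt
Reagents that add atoms: p-toluenesulfinic acid, Cc1ccc(cc1)S(=O)O
Why: Dehydrative SN1-type substitution of an electron-rich benzylic alcohol by a sulfinic acid, in which the 2,4-dioxygenated ring stabilises the cation, reversible capture ends at the sulfur-bound sulfone, and the mild acid should spare the aryl MOM ethers, the aryl silyl ether and the trisubstituted alkenes; the product never meets base, which would expel the ring A aryloxide.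

Step 11
Reactants: 14 rac-2-{2-[5-geranyl-4-(methoxymethoxy)-2-(triisopropylsilyloxy)phenyl]-2-tosylethoxy}-4,6-bis(methoxymethoxy)-5-methylbenzaldehyde
Product: 16 (3R)-3-[5-geranyl-2-hydroxy-4-(methoxymethoxy)phenyl]-5,7-bis(methoxymethoxy)-6-methylchroman-4-one, via ortho-quinone methide aldehyde 15 (not isolated)
Conditions: cis-2-(pentafluorophenyl)-5a,10b-dihydro-4H,6H-indeno[2,1-b][1,2,4]triazolo[4,3-d][1,4]oxazin-2-ium tetrafluoroborate (20 mol %, its enantiomer chosen for (3R)-16), i-Pr2NEt (20 mol %), CsF (1.05 equiv), 18-crown-6 (1.05 equiv), 4 Å MS, THF (0.01 M), −20 °C, Ar; AcOH quench at −20 °C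
Reagents that add atoms: none
Why: Proposed new method: attack of fluoride on silicon liberates the 2'-phenoxide, which pushes out p-toluenesulfinate by 1,4-elimination, and the resulting methide 15 is flat at C3, which erases the configuration of racemic 14; in parallel the triazolylidene binds the formyl carbon, a proton shift gives an enaminol nucleophilic at C4, C4 bonds to C3 so that ring B regains aromaticity, and transfer of the carbinol proton to O-2' lets the azolium leave, which makes the step proton-neutral. The closest known reaction types are carbene-catalysed acyl anion additions to quinone methides formed in situ, carbene-catalysed displacement closures to chroman-4-ones and the enantioselective intramolecular Stetter reaction of salicylaldehyde ethers, none of which joins an aldehyde enantioselectively to a tethered ortho-quinone methide. The pyranone ring closes in the 6-exo-trig mode, since the C3=C1' bond lies outside the new ring. C3 is controlled by the catalyst: the fused indane shields one face of the enaminol, and because only O1 and C2 link the partners and the methide should be (E)-configured, a single C3 face can reach C4 in a chair-like array. The step needs desilylation to outrun deprotonation of the sulfone C3–H (which would eject the ring A aryloxide) and closure to outrun methide dimerisation or a 1,5-hydrogen shift; the affinity of fluoride for silicon, the intramolecular setting, high dilution and reversible re-addition of sulfinate should secure this. At the end only sulfinate and catalytic amine remain as bases, which should be too weak to enolise 16 at −20 °C.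

Step 12
Reactants: 16 (3R)-3-[5-geranyl-2-hydroxy-4-(methoxymethoxy)phenyl]-5,7-bis(methoxymethoxy)-6-methylchroman-4-one
Product: 17 (3R)-3-(5-geranyl-2,4-dihydroxyphenyl)-5,7-dihydroxy-6-methylchroman-4-one (CNP0348256.1)
Conditions: HCl (ca. 1 M in MeOH), 0 °C to rt, stopped at full conversion; pH 6–7 phosphate buffer work-up
Reagents that add atoms: none
Why: Acid-catalysed acetal exchange of aryl MOM ethers, routine on prenylated polyphenols, in which the MOM group at O-5 should fall first so that the 5-OH/C4=O chelate protects the ketone from the 2'-OH, while dilute acid at or below rt and a base-free work-up should avoid chroman formation between 4'-OH and the geranyl alkene and leave C3 untouched.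

Compound list
1 | 2-methylresorcinol | Cc1c(O)cccc1O | starting material
2 | 1,3-bis(methoxymethoxy)-2-methylbenzene | COCOc1cccc(OCOC)c1C | intermediate
3 | 2-[3,5-bis(methoxymethoxy)-4-methylphenyl]-4,4,5,5-tetramethyl-1,3,2-dioxaborolane (formed and consumed in step 2) | COCOc1cc(B2OC(C)(C)C(C)(C)O2)cc(OCOC)c1C | intermediate
4 | 3,5-bis(methoxymethoxy)-4-methylphenol | COCOc1cc(O)cc(OCOC)c1C | intermediate
5 | 2-hydroxy-4,6-bis(methoxymethoxy)-5-methylbenzaldehyde | O=Cc1c(O)cc(OCOC)c(C)c1OCOC | intermediate
6 | 5-bromo-2,4-dihydroxybenzaldehyde | O=Cc1cc(Br)c(O)cc1O | starting material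
7 | 5-bromo-2-hydroxy-4-(methoxymethoxy)benzaldehyde | O=Cc1cc(Br)c(OCOC)cc1O | intermediate
8 | 5-bromo-4-(methoxymethoxy)-2-(triisopropylsilyloxy)benzaldehyde | O=Cc1cc(Br)c(OCOC)cc1O[Si](C(C)C)(C(C)C)C(C)C | intermediate
9 | 4-(methoxymethoxy)-5-(4,4,5,5-tetramethyl-1,3,2-dioxaborolan-2-yl)-2-(triisopropylsilyloxy)benzaldehyde | O=Cc1cc(B2OC(C)(C)C(C)(C)O2)c(OCOC)cc1O[Si](C(C)C)(C(C)C)C(C)C | intermediate
10 | geranyl bromide, (2E)-1-bromo-3,7-dimethylocta-2,6-diene | CC(C)=CCC/C(C)=C/CBr | starting material
11 | 5-geranyl-4-(methoxymethoxy)-2-(triisopropylsilyloxy)benzaldehyde | O=Cc1cc(C/C=C(\C)CCC=C(C)C)c(OCOC)cc1O[Si](C(C)C)(C(C)C)C(C)C | intermediate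
12 | rac-2-[5-geranyl-4-(methoxymethoxy)-2-(triisopropylsilyloxy)phenyl]oxirane | C1OC1c2cc(C/C=C(\C)CCC=C(C)C)c(OCOC)cc2O[Si](C(C)C)(C(C)C)C(C)C | intermediate
13 | rac-2-{2-[5-geranyl-4-(methoxymethoxy)-2-(triisopropylsilyloxy)phenyl]-2-hydroxyethoxy}-4,6-bis(methoxymethoxy)-5-methylbenzaldehyde | O=Cc1c(OCC(O)c2cc(C/C=C(\C)CCC=C(C)C)c(OCOC)cc2O[Si](C(C)C)(C(C)C)C(C)C)cc(OCOC)c(C)c1OCOC | intermediate
14 | rac-2-{2-[5-geranyl-4-(methoxymethoxy)-2-(triisopropylsilyloxy)phenyl]-2-tosylethoxy}-4,6-bis(methoxymethoxy)-5-methylbenzaldehyde | O=Cc1c(OCC(c2cc(C/C=C(\C)CCC=C(C)C)c(OCOC)cc2O[Si](C(C)C)(C(C)C)C(C)C)S(=O)(=O)c2ccc(C)cc2)cc(OCOC)c(C)c1OCOC | intermediate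
15 | 2-{(2E)-2-[3-geranyl-4-(methoxymethoxy)-6-oxocyclohexa-2,4-dien-1-ylidene]ethoxy}-4,6-bis(methoxymethoxy)-5-methylbenzaldehyde (formed and consumed in step 11) | O=Cc1c(OC/C=C2\C=C(C/C=C(\C)CCC=C(C)C)C(OCOC)=CC2=O)cc(OCOC)c(C)c1OCOC | intermediate
16 | (3R)-3-[5-geranyl-2-hydroxy-4-(methoxymethoxy)phenyl]-5,7-bis(methoxymethoxy)-6-methylchroman-4-one | CC(C)=CCC/C(C)=C/Cc1cc([C@@H]2COc3cc(OCOC)c(C)c(OCOC)c3C2=O)c(O)cc1OCOC | intermediate
17 | (3R)-3-(5-geranyl-2,4-dihydroxyphenyl)-5,7-dihydroxy-6-methylchroman-4-one (CNP0348256.1) | CC(C)=CCC/C(C)=C/Cc1cc([C@@H]2COc3cc(O)c(C)c(O)c3C2=O)c(O)cc1O | target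

Total step count: 12. Longest linear sequence: 9 steps (6 → 7 → 8 → 9 → 11 → 12 → 13 → 14 → 16 → 17). The ring A branch (1 → 5) has 3 steps and joins in step 9.

Steps most likely to fail

**Step 11 (labelled).**
- What may go wrong:
  - The carbene may add only sluggishly to the electron-rich aldehyde flanked by two ortho oxygens.
  - The methide is then consumed by dimerisation or by a 1,5-hydrogen shift to the styryl ether.
  - Facial selectivity at C3 may be poor.
  - Residual fluoride may enolise the product.
- The fallback uses known chemistry only. It forms C3–C4 first with normal polarity, adds C2 afterwards and sets C3 by dynamic kinetic resolution. It sets out from 4 and 12 and comes back at 16.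
- N-Bromosuccinimide (MeCN, −20 °C) brominates 4 ortho to the hydroxyl to give 2-bromo-3,5-bis(methoxymethoxy)-4-methylphenol F1. A Meinwald rearrangement of 12 (InCl3 cat., THF, rt) gives [5-geranyl-4-(methoxymethoxy)-2-(triisopropylsilyloxy)phenyl]acetaldehyde F2.
- F1 is deprotonated and bromine–lithium exchanged (n-BuLi, 2.1 equiv, THF, −78 °C) and added to F2 to give the racemic 1,2-diarylethanol F3. MnO2 (CH2Cl2) oxidises this to the 2-hydroxydeoxybenzoin F4.
- Paraformaldehyde and Et2NH (EtOH, 70 °C; Mannich reaction, loss of amine, oxa-Michael closure) bring in C2 and give the racemic 2'-O-TIPS isoflavanone F5.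
- Asymmetric transfer hydrogenation (RuCl[(R,R)-TsDPEN](p-cymene), HCO2H/Et3N, rt), during which C3 epimerises faster than the ketone is reduced, should give the cis-(3R,4R)-isoflavan-4-ol F6.
- Dess–Martin periodinane (NaHCO3-buffered, CH2Cl2, 0 °C) restores the ketone as the (3R)-2'-O-TIPS isoflavanone F7. TBAF buffered with AcOH (THF, 0 °C) then frees O-2' to give 16.

**Step 9.**
- What may go wrong:
  - The phenoxide may attack the benzylic carbon of the very electron-rich epoxide.
  - The silyl group may transfer to the phenoxide, after which O-2' opens the epoxide intramolecularly.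
  - The epoxide may rearrange thermally.
- The fallback reverses the order in which the two nucleophiles meet the C2 unit, so that each bond forms where the substrate is biased. It sets out from 12 and 5 and comes back at 14, so that step 10 is bypassed as well.
- Sodium p-toluenesulfinate in NaH2PO4-buffered aqueous THF (rt to 40 °C) opens 12 at the cation-stabilised benzylic carbon to give the β-hydroxy sulfone 2-[5-geranyl-4-(methoxymethoxy)-2-(triisopropylsilyloxy)phenyl]-2-tosylethanol F8.
- A Mitsunobu etherification of its primary hydroxyl with phenol 5 (PPh3, DIAD, toluene, 0 °C to rt) gives 14 under essentially neutral conditions.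

**Step 10.**
- What may go wrong:
  - The chelation-activated MOM group next to the formyl group may be lost under the sulfinic acid.
  - The cation may lose a proton to give the styryl ether.
  - Capture may stop at the sulfinate ester.
  - Steric congestion between the sulfonyl and the OTIPS group may hold the reaction back.
- The fallback installs the leaving group under basic instead of acidic conditions. It sets out from 13 and comes back at 16 through the same methide 15.
- Ac2O, pyridine and DMAP (CH2Cl2, 0 °C) give the benzylic acetate F9, which is submitted to the conditions of step 11. Desilylation and loss of acetate lead to 15 and on to 16.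
- The price is a more basic by-product, so the reaction would be quenched with AcOH as soon as F9 is consumed.

Further compounds
F1 | step 11 | 2-bromo-3,5-bis(methoxymethoxy)-4-methylphenol | Oc1cc(OCOC)c(C)c(OCOC)c1Br
F2 | step 11 | [5-geranyl-4-(methoxymethoxy)-2-(triisopropylsilyloxy)phenyl]acetaldehyde | O=CCc1cc(C/C=C(\C)CCC=C(C)C)c(OCOC)cc1O[Si](C(C)C)(C(C)C)C(C)C
F3 | step 11 | rac-2-{1-hydroxy-2-[5-geranyl-4-(methoxymethoxy)-2-(triisopropylsilyloxy)phenyl]ethyl}-3,5-bis(methoxymethoxy)-4-methylphenol | OC(Cc1cc(C/C=C(\C)CCC=C(C)C)c(OCOC)cc1O[Si](C(C)C)(C(C)C)C(C)C)c1c(O)cc(OCOC)c(C)c1OCOC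
F4 | step 11 | 1-[2-hydroxy-4,6-bis(methoxymethoxy)-5-methylphenyl]-2-[5-geranyl-4-(methoxymethoxy)-2-(triisopropylsilyloxy)phenyl]ethan-1-one | O=C(Cc1cc(C/C=C(\C)CCC=C(C)C)c(OCOC)cc1O[Si](C(C)C)(C(C)C)C(C)C)c1c(O)cc(OCOC)c(C)c1OCOC
F5 | step 11 | rac-3-[5-geranyl-4-(methoxymethoxy)-2-(triisopropylsilyloxy)phenyl]-5,7-bis(methoxymethoxy)-6-methylchroman-4-one | CC(C)=CCC/C(C)=C/Cc1cc(C2COc3cc(OCOC)c(C)c(OCOC)c3C2=O)c(O[Si](C(C)C)(C(C)C)C(C)C)cc1OCOC
F6 | step 11 | (3R,4R)-3-[5-geranyl-4-(methoxymethoxy)-2-(triisopropylsilyloxy)phenyl]-5,7-bis(methoxymethoxy)-6-methylchroman-4-ol (cis) | CC(C)=CCC/C(C)=C/Cc1cc([C@@H]2COc3cc(OCOC)c(C)c(OCOC)c3[C@@H]2O)c(O[Si](C(C)C)(C(C)C)C(C)C)cc1OCOC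
F7 | step 11 | (3R)-3-[5-geranyl-4-(methoxymethoxy)-2-(triisopropylsilyloxy)phenyl]-5,7-bis(methoxymethoxy)-6-methylchroman-4-one | CC(C)=CCC/C(C)=C/Cc1cc([C@@H]2COc3cc(OCOC)c(C)c(OCOC)c3C2=O)c(O[Si](C(C)C)(C(C)C)C(C)C)cc1OCOC
F8 | step 9 | rac-2-[5-geranyl-4-(methoxymethoxy)-2-(triisopropylsilyloxy)phenyl]-2-tosylethanol | OCC(c1cc(C/C=C(\C)CCC=C(C)C)c(OCOC)cc1O[Si](C(C)C)(C(C)C)C(C)C)S(=O)(=O)c1ccc(C)cc1
F9 | step 10 | rac-2-[2-formyl-3,5-bis(methoxymethoxy)-4-methylphenoxy]-1-[5-geranyl-4-(methoxymethoxy)-2-(triisopropylsilyloxy)phenyl]ethyl acetate | O=Cc1c(OCC(OC(C)=O)c2cc(C/C=C(\C)CCC=C(C)C)c(OCOC)cc2O[Si](C(C)C)(C(C)C)C(C)C)cc(OCOC)c(C)c1OCOC
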